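A neighbour run takes half the substrate and leaves the other amounts as they are, so what I count here should also say how the answer moves with the charge.

substrate 0.093 M (fed, over 8.0 s); acid 0.279 mM; scavenger 0.500 equiv; time 1.0 min

    substrate + weak acid ⇌ idle adduct, settled at all times (K1 = 1800 L mol⁻¹)
    weak acid ⇌ conjugate base + acid, settled at all times (K2 = 1.6 × 10⁻⁸ M)
    substrate + acid → weak acid + acid + target (k3 = 87.1 L mol⁻¹ s⁻¹)
    weak acid + scavenger → scavenged by-product (k4 = 6.68 L mol⁻¹ s⁻¹)
    substrate + target → side product (k5 = 0.448 L mol⁻¹ s⁻¹)
    substrate → weak acid + target (k6 = 0.00705 s⁻¹)

- acid is the free proton; pH is minus the decimal logarithm of its molar concentration
- percentages count the substrate that a species holds: one side product counts as two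
- weak acid is meant together with its idle adduct
- what has gone from substrate into another species counts as reacted, even if it can come back
- run time (flask): 1.0 min

* part of the substrate that has reacted at 1.0 min
* pH of the solution at 1.0 min

Does the acid stay? It is given back each time it acts. Even with the whole charge as weak acid, the balance allows 0.00533 mM of conjugate base, far less than the 0.279 mM of acid. So I expect the pH of the charged acid, and the acid-carried step is pseudo-first-order in substrate.

How many lifetimes does free substrate get? The acid-carried step is quicker than the uncatalysed one, and together they give 0.0314 s⁻¹. Substrate arrives on average at mid-feed, so it has 56.0 s in the flask, which makes 1.76 lifetimes. Counting these two steps and no other, I put the reacted part above 82.7%.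

Does target speed this up? Substrate also dies on target, and target stops growing at a ceiling of 70.0 mM, where making equals loss. That is below the charge, so I must count this loss. My guess is that target averages half of it, so this loss adds half of the first constant. The lifetime count, meaning the loss constant of free substrate with target at its mean, times the mean time in the flask, is then 2.63. I leave the idle adduct out of it. That gives 92.8% reacted.

The forecast gives 92.5% and pH 3.55, holding that “the weak acid barely dissociates against it”. Its grounds lean on the adduct, and mine on the loss on target.

The flask gives 92.3% reacted and pH 3.55. The idle adduct holds 29.9% of the substrate charged at 1.00 min, yet the binding makes next to no difference to the reacted part. My count of 2.63 lifetimes leaves 7.21%, and this flask holds 7.74% as free substrate, while its target reads 33.6 mM at 1.00 min, less than the 35.0 mM I took as its mean. For the neighbour with half the substrate, I assume that mean target falls in step with the charge, so the loss on target adds a quarter of the first constant. The count becomes 2.19, which means 88.9% reacted, and that neighbour gives 89.0%.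

(All constants belong to no real substance; the run is a simulation.)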